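**Retrosynthetic overview**
1. The last operation is hydrogenolysis of five benzyl ethers. The skeleton and both stereocentres are already in place by then.
2. Key disconnection: both pyranone rings are opened at once. The flavone ring goes back to a 2-hydroxyaryl 1,3-diketone. The flavanonol ring goes back to a MOM-masked phenol plus an (αR,βS)-chalcone epoxide. Both rings close in one acid charge.
3. The diketone is cut at CH2–CO, giving lithiated 4,6-di-O-benzylphloroacetophenone and a biaryl epoxy acid that is activated in the same pot.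
4. The epoxy acid comes from poly-L-leucine epoxidation of a biaryl chalcone acid. That acid comes from Claisen–Schmidt condensation of a biaryl acetophenone ester with 4-benzyloxybenzaldehyde.
5. The biaryl bond is made first, between two simple benzenes (iodinated di-O-benzylphloroacetophenone and methyl 3-bromo-4-hydroxybenzoate). Ring order: oxirane first, then both pyranones together.

Assumption: the SMILES carries no axial descriptor, and a biaryl with three small ortho oxygens rotates at room temperature. Only C-2 and C-3 are therefore controlled, and protected intermediates may show rotamers in NMR.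
Ring labels: the flavone half has rings A (benzo), C (pyranone) and B (aryl carrying the biaryl bond). The flavanonol half has rings A', C' and B'.

**Step 1**
Reactants: 1 2',4',6'-trihydroxyacetophenone (phloroacetophenone)
Product: 2 1-[2,4-bis(benzyloxy)-6-hydroxyphenyl]ethan-1-one
Conditions: BnBr (2.1 equiv), K2CO3 (2.2 equiv), DMF, 60 °C
Reagents that add atoms: benzyl bromide, BrCc1ccccc1
Why: Williamson ether synthesis, in which the last phenol stays free because it is chelated to the acetyl group and is far less nucleophilic.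

**Step 2**
Reactants: 2 1-[2,4-bis(benzyloxy)-6-hydroxyphenyl]ethan-1-one
Product: 3 1-[4,6-bis(benzyloxy)-2-hydroxy-3-iodophenyl]ethan-1-one
Conditions: NIS (1.05 equiv), TFA (10 mol%), MeCN, 0 °C to rt, dark
Reagents that add atoms: N-iodosuccinimide, O=C1CCC(=O)N1I
Why: Electrophilic aromatic iodination goes ortho to the free chelated phenol (C-3) and not between the two bulky benzyloxy groups, as is known for the corresponding 4,6-dialkyl ethers, and this places the halogen next to the oxygen that later becomes O-1 of ring C'.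

**Step 3**
Reactants: 4 methyl 3-bromo-4-hydroxybenzoate; 3 1-[4,6-bis(benzyloxy)-2-hydroxy-3-iodophenyl]ethan-1-one
Product: 6 methyl 3-[3-acetyl-4,6-bis(benzyloxy)-2-hydroxyphenyl]-4-hydroxybenzoate, via pinacol boronate 5 (not isolated)
Conditions: (a) 4 (1.4 equiv), B2pin2 (1.4 equiv), Pd(dppf)Cl2 (3 mol%), KOAc, 1,4-dioxane, 90 °C; (b) add 3 (1.0 equiv), Pd(OAc)2 (3 mol%), SPhos (6 mol%), aq K3PO4, 90 °C
Reagents that add atoms: bis(pinacolato)diboron, CC1(C)OB(OC1(C)C)B1OC(C)(C)C(C)(C)O1 (its boryl group is in 5 only; no reagent atom remains in 6)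
Why: One-pot Miyaura borylation and Suzuki–Miyaura coupling, in which the iodide is the only halide present when it is added, the SPhos complex of zerovalent palladium inserts into the doubly ortho-substituted C–I bond, and both phenols are carried as phenoxides.

**Step 4**
Reactants: 6 methyl 3-[3-acetyl-4,6-bis(benzyloxy)-2-hydroxyphenyl]-4-hydroxybenzoate
Product: 7 methyl 3-[3-acetyl-4,6-bis(benzyloxy)-2-(methoxymethoxy)phenyl]-4-(methoxymethoxy)benzoate
Conditions: NaH (2.3 equiv), MOMCl (2.6 equiv), DMF, 0 °C to rt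
Reagents that add atoms: chloromethyl methyl ether, COCCl
Why: Double O-alkylation (acetal protection) of both sodium phenoxides in one step, which marks the future O-1 of ring C' with an acid-labile group while its ortho competitor stays benzylated.

**Step 5**
Reactants: 7 methyl 3-[3-acetyl-4,6-bis(benzyloxy)-2-(methoxymethoxy)phenyl]-4-(methoxymethoxy)benzoate; 8 4-(benzyloxy)benzaldehyde
Product: 9 3-{4,6-bis(benzyloxy)-3-[(2E)-3-(4-benzyloxyphenyl)prop-2-enoyl]-2-(methoxymethoxy)phenyl}-4-(methoxymethoxy)benzoic acid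
Conditions: 8 (1.3 equiv), KOH (10 equiv), EtOH/THF/H2O, rt 24 h then 50 °C; AcOH to pH 5 at 0 °C
Reagents that add atoms: potassium hydroxide, [K+].[OH-] (oxygen of the new CO2H)
Why: Claisen–Schmidt condensation of the only enolisable ketone with a non-enolisable aldehyde gives the E-enone by E1cB loss of water, and the same hydroxide saponifies the methyl ester, while the MOM and benzyl ethers are stable to base.

**Step 6**
Reactants: 9 3-{4,6-bis(benzyloxy)-3-[(2E)-3-(4-benzyloxyphenyl)prop-2-enoyl]-2-(methoxymethoxy)phenyl}-4-(methoxymethoxy)benzoic acid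
Product: 10 3-{4,6-bis(benzyloxy)-3-[(2R,3S)-3-(4-benzyloxyphenyl)oxirane-2-carbonyl]-2-(methoxymethoxy)phenyl}-4-(methoxymethoxy)benzoic acid
Conditions: poly-L-leucine (silica-supported), urea·H2O2 (3 equiv), DBU (2.5 equiv), THF, rt; citric acid work-up, recrystallise
Reagents that add atoms: urea–hydrogen peroxide, NC(N)=O.OO
Why: Juliá–Colonna epoxidation, in which hydroperoxide adds in conjugate fashion to the enone held at the helical N-terminus of poly-L-leucine, which for chalcones (2'-O-MOM flavonoid chalcones included) gives the trans-(αR,βS)-epoxide, with the remote carboxylate a spectator as its DBU salt.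

**Step 7 (key step)**
Reactants: 10 3-{4,6-bis(benzyloxy)-3-[(2R,3S)-3-(4-benzyloxyphenyl)oxirane-2-carbonyl]-2-(methoxymethoxy)phenyl}-4-(methoxymethoxy)benzoic acid; 2 1-[2,4-bis(benzyloxy)-6-hydroxyphenyl]ethan-1-one
Product: 14 (2R,3R)-5,7-bis(benzyloxy)-2-[4-(benzyloxy)phenyl]-8-{5-[5,7-bis(benzyloxy)-4-oxo-4H-chromen-2-yl]-2-hydroxyphenyl}-3-hydroxy-2,3-dihydro-4H-chromen-4-one, via acyl imidazolide 11 (not isolated), via dilithium enolate-phenoxide 12 (not isolated), via epoxy 1,3-diketone 13 (not isolated)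
Conditions: (a) 10, CDI (1.05 equiv), THF, rt, 1 h; (b) 2 (3.3 equiv), LiN(SiMe3)2 (6.6 equiv), THF, −78 °C, add solution (a), −78 to −20 °C; (c) 3 M HCl in MeOH (excess), 55–60 °C, 4–8 h
Reagents that add atoms: 1,1'-carbonyldiimidazole, O=C(n1ccnc1)n1ccnc1 (imidazolyl group in 11 only); LiN(SiMe3)2, [Li+].C[Si](C)(C)[N-][Si](C)(C)C (lithium in 12 only); no reagent atom remains in 14
Why: Proposed new method: the closest known reactions are the Baker–Venkataraman-type C-acylation of a lithiated 2-hydroxyacetophenone (any O-acylated material reaches the same diketone by acyl shift, surplus enolate serves as the only base, and the oxirane C–H is not enolisable for strain reasons), the acid cyclodehydration of such diketones to flavones, and the HCl/MeOH unmasking and cyclisation of 2'-O-MOM chalcone epoxides to trans-dihydroflavonols, and they are merged here because one acid charge triggers both closures: the free ring A phenol adds to the diketone and loses water (ring C), while loss of the ring A' MOM group frees the only available ortho phenol (the other is benzylated, so only the 8-aryl isomer can form), which opens the protonated oxirane 6-endo at the p-benzyloxybenzylic carbon with inversion (βS becomes 2R) and leaves the untouched αR centre as 3R, any SN1 leakage also collapsing to the favoured 2,3-trans isomer.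

**Step 8**
Reactants: 14 (2R,3R)-5,7-bis(benzyloxy)-2-[4-(benzyloxy)phenyl]-8-{5-[5,7-bis(benzyloxy)-4-oxo-4H-chromen-2-yl]-2-hydroxyphenyl}-3-hydroxy-2,3-dihydro-4H-chromen-4-one
Product: 15 (2R,3R)-8-[5-(5,7-dihydroxy-4-oxo-4H-chromen-2-yl)-2-hydroxyphenyl]-3,5,7-trihydroxy-2-(4-hydroxyphenyl)-2,3-dihydro-4H-chromen-4-one (CNP0374521.1)
Conditions: H2 (1 atm), Pd/C (10 wt% Pd), THF/MeOH, rt, stop at full conversion
Reagents that add atoms: none
Why: Catalytic hydrogenolysis of five aryl benzyl ethers under neutral conditions, which at 1 atm and rt leaves the flavone C=C, the ketones and the cyclic C-2–O bond untouched and cannot epimerise C-2 or C-3.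

**Compound list**
1 | 2',4',6'-trihydroxyacetophenone | CC(=O)c1c(O)cc(O)cc1O | starting material
2 | 1-[2,4-bis(benzyloxy)-6-hydroxyphenyl]ethan-1-one | CC(=O)c1c(O)cc(OCc2ccccc2)cc1OCc1ccccc1 | intermediate
3 | 1-[4,6-bis(benzyloxy)-2-hydroxy-3-iodophenyl]ethan-1-one | CC(=O)c1c(O)c(I)c(OCc2ccccc2)cc1OCc1ccccc1 | intermediate
4 | methyl 3-bromo-4-hydroxybenzoate | COC(=O)c1ccc(O)c(Br)c1 | starting material
5 | methyl 4-hydroxy-3-(4,4,5,5-tetramethyl-1,3,2-dioxaborolan-2-yl)benzoate | COC(=O)c1ccc(O)c(c1)B1OC(C)(C)C(C)(C)O1 | intermediate (not isolated)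
6 | methyl 3-[3-acetyl-4,6-bis(benzyloxy)-2-hydroxyphenyl]-4-hydroxybenzoate | COC(=O)c1ccc(O)c(c1)-c1c(O)c(C(C)=O)c(OCc2ccccc2)cc1OCc1ccccc1 | intermediate
7 | methyl 3-[3-acetyl-4,6-bis(benzyloxy)-2-(methoxymethoxy)phenyl]-4-(methoxymethoxy)benzoate | COC(=O)c1ccc(OCOC)c(c1)-c1c(OCOC)c(C(C)=O)c(OCc2ccccc2)cc1OCc1ccccc1 | intermediate
8 | 4-(benzyloxy)benzaldehyde | O=Cc1ccc(OCc2ccccc2)cc1 | starting material
9 | (E)-chalcone acid | OC(=O)c1ccc(OCOC)c(c1)-c1c(OCOC)c(C(=O)/C=C/c2ccc(OCc3ccccc3)cc2)c(OCc2ccccc2)cc1OCc1ccccc1 | intermediate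
10 | (2R,3S)-epoxy acid | OC(=O)c1ccc(OCOC)c(c1)-c1c(OCOC)c(C(=O)[C@@H]2O[C@H]2c2ccc(OCc3ccccc3)cc2)c(OCc2ccccc2)cc1OCc1ccccc1 | intermediate
11 | acyl imidazolide of 10 | O=C(n1ccnc1)c1ccc(OCOC)c(c1)-c1c(OCOC)c(C(=O)[C@@H]2O[C@H]2c2ccc(OCc3ccccc3)cc2)c(OCc2ccccc2)cc1OCc1ccccc1 | intermediate (not isolated)
12 | dilithium enolate-phenoxide of 2 | [Li+].[Li+].C=C([O-])c1c([O-])cc(OCc2ccccc2)cc1OCc1ccccc1 | intermediate (not isolated)
13 | epoxy 1,3-diketone (keto form) | O=C(CC(=O)c1c(O)cc(OCc2ccccc2)cc1OCc1ccccc1)c1ccc(OCOC)c(c1)-c1c(OCOC)c(C(=O)[C@@H]2O[C@H]2c2ccc(OCc3ccccc3)cc2)c(OCc2ccccc2)cc1OCc1ccccc1 | intermediate (not isolated)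
14 | (2R,3R)-pentabenzyl ether of the target | O=C1c2c(OCc3ccccc3)cc(OCc3ccccc3)c(-c3cc(-c4cc(=O)c5c(OCc6ccccc6)cc(OCc6ccccc6)cc5o4)ccc3O)c2O[C@H](c2ccc(OCc3ccccc3)cc2)[C@H]1O | intermediate
15 | CNP0374521.1, (2R,3R) | O=C1c2c(O)cc(O)c(-c3cc(-c4cc(=O)c5c(O)cc(O)cc5o4)ccc3O)c2O[C@H](c2ccc(O)cc2)[C@H]1O | target

**Totals**
Total steps: 8.
Longest linear sequence: 8 (1, 2, 3, 6, 7, 9, 10, 14, 15). Compound 2 is used a second time in step 7.

**Three steps most likely to fail**

**Step 7.**
- Risks:
  - The enolate meets an acyl donor that also carries an epoxy ketone.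
  - In the acid phase, MeOH or chloride can open the oxirane before the phenol is free. This costs yield and gives some 2,3-cis isomer, which is removed by chromatography (the trans isomer shows J(2,3) of about 11–12 Hz).
  - Partial loss of a 5-O-benzyl group after ring closure is harmless, because step 8 removes all benzyl groups anyway.
- Fallback: it sets out from 10 (with 2) and replaces the intermolecular acylation by an intramolecular one.
  - Steglich esterification (EDC, DMAP, CH2Cl2) of 10 with the phenol of 2 gives the 2-acetyl-3,5-bis(benzyloxy)phenyl ester F1.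
  - A true Baker–Venkataraman acyl shift (LiN(SiMe3)2, 2.2 equiv, THF, −78 to −20 °C) converts F1 into the diketone.
  - The route is rejoined at 13, now isolated and purified, which is then closed to 14 with methanolic HCl.

**Step 6.**
- Risk: the aryl ketone has two ortho substituents and is twisted, and phloroglucinol-type chalcones are known to give slower reactions and lower ee with polyamino acid catalysts.
- Fallback: it sets out from 9 and replaces catalysis by resolution.
  - Weitz–Scheffer epoxidation (30% H2O2, NaOH, MeOH/THF) gives the racemic trans-epoxy acid F2.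
  - The carboxylic acid handle is used for classical resolution by crystallising the 1-phenylethylammonium salt of the (2R,3S)-acid F3. The amine enantiomer is chosen so that this salt is the less soluble one.
  - Release with aqueous citric acid returns to the route at 10.

**Step 3.**
- Risk: two free phenols are present, the 2-hydroxyaryl boronate is prone to protodeboronation, and the iodide is hindered and electron-rich.
- Fallback: it sets out from 3 and 4 and masks both phenols before any palladium chemistry.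
  - NaH/MOMCl turns 3 into 1-[4,6-bis(benzyloxy)-3-iodo-2-(methoxymethoxy)phenyl]ethan-1-one F4.
  - The same conditions turn 4 into methyl 3-bromo-4-(methoxymethoxy)benzoate F5.
  - Miyaura borylation of F5 gives the isolated methyl 4-(methoxymethoxy)-3-(4,4,5,5-tetramethyl-1,3,2-dioxaborolan-2-yl)benzoate F6.
  - Suzuki coupling of F4 with F6 (Pd(OAc)2, SPhos, K3PO4, toluene/H2O) returns to the route at 7. Compound 6 and step 4 then drop out, for a net two extra steps.

**Further compounds**
F1 | step 7 | 2-acetyl-3,5-bis(benzyloxy)phenyl ester of 10 | CC(=O)c1c(OC(=O)c2ccc(OCOC)c(c2)-c2c(OCOC)c(C(=O)[C@@H]3O[C@H]3c3ccc(OCc4ccccc4)cc3)c(OCc3ccccc3)cc2OCc2ccccc2)cc(OCc2ccccc2)cc1OCc1ccccc1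
F2 | step 6 | racemic trans-epoxy acid (1:1 mixture of 10 and its enantiomer) | OC(=O)c1ccc(OCOC)c(c1)-c1c(OCOC)c(C(=O)[C@@H]2O[C@H]2c2ccc(OCc3ccccc3)cc2)c(OCc2ccccc2)cc1OCc1ccccc1.OC(=O)c1ccc(OCOC)c(c1)-c1c(OCOC)c(C(=O)[C@H]2O[C@@H]2c2ccc(OCc3ccccc3)cc2)c(OCc2ccccc2)cc1OCc1ccccc1
F3 | step 6 | 1-phenylethylammonium salt of the (2R,3S)-acid (the single-enantiomer amine is drawn without its stereodescriptor) | CC([NH3+])c1ccccc1.[O-]C(=O)c1ccc(OCOC)c(c1)-c1c(OCOC)c(C(=O)[C@@H]2O[C@H]2c2ccc(OCc3ccccc3)cc2)c(OCc2ccccc2)cc1OCc1ccccc1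
F4 | step 3 | 1-[4,6-bis(benzyloxy)-3-iodo-2-(methoxymethoxy)phenyl]ethan-1-one | CC(=O)c1c(OCOC)c(I)c(OCc2ccccc2)cc1OCc1ccccc1
F5 | step 3 | methyl 3-bromo-4-(methoxymethoxy)benzoate | COCOc1ccc(cc1Br)C(=O)OC
F6 | step 3 | methyl 4-(methoxymethoxy)-3-(4,4,5,5-tetramethyl-1,3,2-dioxaborolan-2-yl)benzoate | COCOc1ccc(cc1B1OC(C)(C)C(C)(C)O1)C(=O)OC
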